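in all of them: free catalyst 0.00160 M
- Wednesday's: starting material 0.800 M
- Friday's: starting material 1.60 M
- Tuesday's: starting material 0.800 M; time 60 h

| run | time / h | [target] / M |
|---|---|---|
| Wednesday's run | 0.40 | 0.0366 |
| Wednesday's run | 0.76 | 0.0692 |
| Wednesday's run | 1.4 | 0.1267 |
| Wednesday's run | 2.8 | 0.2468 |
| Wednesday's run | 5.3 | 0.4316 |
| Wednesday's run | 10 | 0.5557 |
| Friday's run | 0.40 | 0.0256 |
| Friday's run | 0.76 | 0.0582 |
| Friday's run | 1.4 | 0.1061 |
| Friday's run | 2.8 | 0.2247 |
| Friday's run | 5.3 | 0.4406 |
| Friday's run | 10 | 0.6849 |

(readings scatter by 0.002 M)

- order of the initial rate in [starting material], near the charge of the Wednesday's run, the rate being that where two percent of its starting material are target (one fixed amount of target, the same in the runs compared)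
- target in the Tuesday's run at 60 h, as a share of the starting material charged

- Overall: starting material -> target, with free catalyst as catalyst.
- Constant volume, constant temperature.
- A reading of a species includes what of it is bound.
- An order is taken over about fifteen percent of the charge, up and down.

Late in Wednesday's run the target slows hard: 0.124 M arrives in the 4.70 h between 5.3 h and 10 h. The mean rate drops from 0.0858 M h⁻¹ over the interval ending at 2.8 h to 0.0739 M h⁻¹ over the next. Carrying that fall forward between interval midpoints puts the rate at 5.3 h near 0.0663 M h⁻¹.

Now replace the tail by one falling exponential, so that target still to come over present rate is a constant time τ. If the late gain were the whole tail, τ would be 1.87 h, and the plateau would be the last reading, 69.5% of the charge.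

That link is weak. An exponential with this τ keeps a fraction 0.0811 of its area beyond 10 h, so the gain covers a cut-off tail. Reforged, the value is 2.04 h, the draining time, target still to come over present rate. This estimate leaves 0.0134 M to come after 10 h in Wednesday's run.

Tuesday's flask has Wednesday's charge, and 60 h lies 24.5 draining times past that reading, so the reckoning commits to 71.1%. For the order, Friday's target at 1.4 h stands below Wednesday's, an average of −0.256 across the doubling.

The forecast holds an order of −0.1 and a share of 78%, with “an upside tail if the catalyst survives”, and both stand above this reckoning.

The simulation gives an order of −0.22 and, for Tuesday's flask at 60 h, a share of 71.5%.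

    free catalyst + starting material ⇌ catalyst-substrate complex, settled at all times (2.080 L mol⁻¹)
    catalyst-substrate complex + free catalyst → target + 2 free catalyst (1.487 × 10⁵ L mol⁻¹ h⁻¹)
    2 starting material → homo dimer (0.1055 L mol⁻¹ h⁻¹)
    free catalyst → spent catalyst (0.03499 h⁻¹)

Taking Tuesday's target at 60 h as the end of the tail, and the rate estimated for Wednesday's run at 5.3 h on the same charge, the draining time comes to 2.11 h. The tail in Tuesday's flask closes short of full conversion because pairs of starting material leave as homo dimer: with that path taken away, target at 60 h goes from 71.5% to >99.9%.

The data come from a simulation from invented constants, noise included.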